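**Plan**

- Labels used below: ring C1 (C=O), C2 (C–CH3, epoxide), C3 (epoxide CH), C4 (CH2), C5 (CH), C6 (CH–O-angeloyl); side chain C7 (the C=CH2 carbon), C8 (CH–OAc, oxygen O8), then the prenyl group.
- Retrosynthesis: the C1 ketone and the epoxide come from hydroxyl-directed epoxidation of the C1 allylic alcohol of a 2-methyl-enone; the two esters come from the C6 and C8 hydroxyls; the ring is then cut at C4–C5 and C2–C3, and a helper bond C4–C(=O) of a lactone is added.
- Enabling feature: O8 is joined to C5 through C8–C7, so a propiolate on O8 reaches the diene terminus C5 through a six-membered lactone; C1(=O)/C2–CH3 is an ethyl ketone, hence the silyl enol ether diene C2=C1(OSi)–C6=C5.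
- Forward: the chain is built first (allylboration of 2-bromoacrolein, cross-metathesis to prenyl, Heck coupling to the dienone, propiolate ester). The carbocycle and a temporary δ-lactone then close together. The enol ether next delivers O6, and the lactone carbonyl leaves as CO2, giving the 2-methyl-enone and free O8–H.
- Stereochemistry: C8 by reagent control; C5 from C8 through the lactone transition state; C6 by Rubottom oxidation anti to C5; the C1 carbinol by axial hydride; C2/C3 by vanadium delivery syn to that hydroxyl (cis to the side chain); the angelate Z geometry from angelic acid.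

Key step: step 5

Remark: 2-bromoacrolein (otherwise one step from acrolein) and the (−)-Ipc2B(allyl) solution are treated as purchased materials.

**Route**

Step 1
Reactants: 1 2-bromoprop-2-enal (2-bromoacrolein)
Product: 2 (3S)-2-bromohexa-1,5-dien-3-ol
Conditions: (−)-Ipc2B(allyl), Et2O, −78 °C; then NaOH, H2O2, 0 °C
Reagents that add atoms: (−)-B-allyldiisopinocampheylborane (the antipode made from (+)-α-pinene), C=CCB([C@@H]1C[C@@H]2C[C@@H](C2(C)C)[C@H]1C)[C@@H]1C[C@@H]2C[C@@H](C2(C)C)[C@H]1C
Why: Brown asymmetric allylboration through a chair transition state should deliver allyl to one aldehyde face and set C8 as S (the facial sense known for benzaldehyde with this antipode), the alkenyl bromide being inert.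

Step 2
Reactants: 2 (3S)-2-bromohexa-1,5-dien-3-ol; 3 2-methylbut-2-ene
Product: 4 (3S)-2-bromo-6-methylhepta-1,5-dien-3-ol
Conditions: 3 (large excess), second-generation Hoveyda–Grubbs catalyst (3 mol %), CH2Cl2, 40 °C
Reagents that add atoms: none
Why: Olefin cross-metathesis should cap the terminal alkene as the prenyl group, while the hindered, electron-poor 1,1-disubstituted bromoalkene stays out of the cycle and C8 is untouched.

Step 3
Reactants: 4 (3S)-2-bromo-6-methylhepta-1,5-dien-3-ol; 5 pent-1-en-3-one
Product: 6 (4E,7S)-7-hydroxy-10-methyl-6-methylideneundeca-4,9-dien-3-one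
Conditions: Pd(OAc)2 (5 mol %), P(o-tol)3 (10 mol %), Et3N, MeCN, 70 °C
Reagents that add atoms: none
Why: Heck reaction of the alkenyl bromide with the vinyl ketone should give the E dienone (syn insertion, syn β-hydride elimination) and keep the C7 methylidene, because the halide sits on C7.

Step 4
Reactants: 6 (4E,7S)-7-hydroxy-10-methyl-6-methylideneundeca-4,9-dien-3-one; 7 prop-2-ynoic acid
Product: 8 (4E,7S)-10-methyl-6-methylidene-3-oxoundeca-4,9-dien-7-yl prop-2-ynoate
Conditions: DCC, DMAP (5 mol %), CH2Cl2, −20 °C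
Reagents that add atoms: none
Why: Steglich esterification at low temperature should acylate O8 with retention at C8, installing the two-carbon dienophile together with its activating carbonyl as a temporary tether.

Step 5
Reactants: 8 (4E,7S)-10-methyl-6-methylidene-3-oxoundeca-4,9-dien-7-yl prop-2-ynoate
Product: 10 (3S,4aR,7S)-6-[(tert-butyldimethylsilyl)oxy]-7-methyl-4-methylidene-3-(3-methylbut-2-en-1-yl)-3,4,4a,7-tetrahydro-1H-isochromen-1-one, via silyl dienol ether 9 (not isolated)
Conditions: TBSOTf, iPr2NEt, CH2Cl2, −78 to 0 °C; then PhMe (0.01 M), BHT, 110 °C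
Reagents that add atoms: tert-butyldimethylsilyl triflate, CC(C)(C)[Si](C)(C)OS(=O)(=O)C(F)(F)F
Why: Soft enolisation turns the ethyl ketone into the (Z)-2-silyloxy-diene C2=C1(OSi)–C6=C5, which on heating should undergo a concerted, asynchronous intramolecular [4+2] cycloaddition with the propiolate on O8 (nucleophilic C2 to the β-alkyne carbon C3, C5 to the ester-bearing C4). The closest known reaction type is the ester-tethered intramolecular Diels–Alder reaction of dienyl propiolates and of 2-silyloxy-dienes. The carbocycle closes as a six-membered cyclohexa-1,4-diene by [4+2] addition, and the δ-lactone O8–C(=O)–C4–C5–C7–C8 closes as the six-membered ring of a tether attached at the diene terminus, fused at C4–C5. C5 is set by C8: in the lactone-forming transition state the prenyl group should take the outward pseudo-equatorial site and not the site over the diene, which from (S)-C8 gives the C5 configuration of the target; the C2 methyl centre (from the Z enol ether) is erased later. The step needs regio-, peri- and facial selectivity: the tether fixes which alkyne carbon meets C5 and agrees with the diene polarity, the other diene C6=C5–C7=CH2 cannot compete because the tether leaves from its inner carbon C7 (a bridgehead alkene would result), and the facial preference rests on the single C8 stereocentre.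

Step 6
Reactants: 10 the cycloadduct of step 5
Product: 12 (3S,4aR,5S,7S)-5-[(tert-butyldimethylsilyl)oxy]-7-methyl-4-methylidene-3-(3-methylbut-2-en-1-yl)-4,4a,5,7-tetrahydro-1H-isochromene-1,6(3H)-dione, via silyloxy epoxide 11 (not isolated)
Conditions: DMDO (1.05 equiv), acetone/CH2Cl2, −78 °C; then PPTS (5 mol %), 0 °C
Reagents that add atoms: dimethyldioxirane, CC1(C)OO1
Why: Rubottom oxidation should epoxidise the silyl enol ether (the most electron-rich alkene) on the face opposite the C5 substituent and the C2 methyl, and the acid-promoted 1,4-silyl shift then gives the C6 silyl ether trans to C5.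

Step 7
Reactants: 12 the silyloxy keto lactone of step 6
Product: 14 (5S,6S)-6-[(tert-butyldimethylsilyl)oxy]-5-[(3S)-3-hydroxy-6-methylhepta-1,5-dien-2-yl]-2-methylcyclohex-2-en-1-one, via hydroxy acid 13 (not isolated)
Conditions: LiOH·H2O, THF/H2O, 0 to 23 °C; then AcOH to pH 5, 60 °C
Reagents that add atoms: none
Why: Saponification opens the unsaturated δ-lactone, and once the ring alkene has moved into conjugation with the C1 ketone the acid is a vinylogous β-keto acid (Hagemann type) that should lose CO2 on warming through its dienol, which ketonises to the 2-methyl-enone; C4 ends as CH2, O8–H is freed, and C5 and C6 (already trans-diequatorial) are unchanged.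

Step 8
Reactants: 14 the hydroxy enone of step 7
Product: 15 (3S)-2-[(1S,2S)-2-[(tert-butyldimethylsilyl)oxy]-4-methyl-3-oxocyclohex-4-en-1-yl]-6-methylhepta-1,5-dien-3-yl acetate
Conditions: Ac2O, pyridine, DMAP (cat.), CH2Cl2, 0 °C
Reagents that add atoms: acetic anhydride, CC(=O)OC(C)=O
Why: DMAP-catalysed acylation of the only free hydroxyl installs the C8 acetate with retention.

Step 9
Reactants: 15 the silyl ether acetate of step 8
Product: 16 (3S)-2-[(1S,2S)-2-hydroxy-4-methyl-3-oxocyclohex-4-en-1-yl]-6-methylhepta-1,5-dien-3-yl acetate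
Conditions: HF·pyridine, THF, 0 °C
Reagents that add atoms: none
Why: Fluoride-mediated desilylation under mildly acidic conditions should free the C6 hydroxyl and leave the acetate, the enone and the C6 configuration alone.

Step 10
Reactants: 16 the hydroxy enone acetate of step 9; 17 (2Z)-2-methylbut-2-enoic acid (angelic acid)
Product: 18 (1S,6S)-6-[(3S)-3-(acetyloxy)-6-methylhepta-1,5-dien-2-yl]-3-methyl-2-oxocyclohex-3-en-1-yl (2Z)-2-methylbut-2-enoate
Conditions: 17, 2,4,6-trichlorobenzoyl chloride, Et3N, PhMe, 23 °C; then 16, 75 °C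
Reagents that add atoms: none
Why: Yamaguchi-type mixed-anhydride esterification without a nucleophilic catalyst should acylate the C6 hydroxyl under conditions of the kind used to keep the Z geometry of angelates.

Step 11
Reactants: 18 the angeloyloxy enone of step 10
Product: 19 (1S,2S,6S)-6-[(3S)-3-(acetyloxy)-6-methylhepta-1,5-dien-2-yl]-2-hydroxy-3-methylcyclohex-3-en-1-yl (2Z)-2-methylbut-2-enoate
Conditions: NaBH4, CeCl3·7H2O, MeOH, −78 °C
Reagents that add atoms: none
Why: Luche reduction should give 1,2-reduction by axial hydride delivery to the half-chair enone with pseudo-equatorial C5 and C6 substituents, so the new C1 hydroxyl is trans to the C6 ester and cis to the C5 side chain (as carvone gives cis-carveol).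

Step 12
Reactants: 19 the allylic alcohol of step 11
Product: 20 (1R,2R,3S,4S,6S)-4-[(3S)-3-(acetyloxy)-6-methylhepta-1,5-dien-2-yl]-2-hydroxy-1-methyl-7-oxabicyclo[4.1.0]heptan-3-yl (2Z)-2-methylbut-2-enoate
Conditions: VO(acac)2 (5 mol %), t-BuOOH, CH2Cl2, 0 to 23 °C
Reagents that add atoms: tert-butyl hydroperoxide, CC(C)(C)OO
Why: Vanadium-catalysed hydroxyl-directed epoxidation should deliver oxygen to the C2=C3 alkene from the face of the C1 hydroxyl only, setting C2 and C3 with the epoxide cis to the side chain and leaving the prenyl, methylidene and angelate alkenes alone.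

Step 13
Reactants: 20 the epoxy alcohol of step 12
Product: 21 (1S,3S,4S,6S)-4-[(3S)-3-(acetyloxy)-6-methylhepta-1,5-dien-2-yl]-1-methyl-2-oxo-7-oxabicyclo[4.1.0]heptan-3-yl (2Z)-2-methylbut-2-enoate (CNP0125636.1)
Conditions: Dess–Martin periodinane, NaHCO3, CH2Cl2, 0 to 23 °C
Reagents that add atoms: none
Why: Dess–Martin oxidation under buffered conditions should convert the C1 carbinol to the ketone without touching the epoxide, the two esters or the epimerisable C6 centre.

**Compound list**

1 | 2-bromoprop-2-enal | C=C(Br)C=O | starting material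
2 | (3S)-2-bromohexa-1,5-dien-3-ol | C=C(Br)[C@H](CC=C)O | intermediate
3 | 2-methylbut-2-ene | CC=C(C)C | starting material
4 | (3S)-2-bromo-6-methylhepta-1,5-dien-3-ol | C=C(Br)[C@H](CC=C(C)C)O | intermediate
5 | pent-1-en-3-one | CCC(=O)C=C | starting material
6 | (4E,7S)-7-hydroxy-10-methyl-6-methylideneundeca-4,9-dien-3-one | CCC(=O)/C=C/C(=C)[C@H](CC=C(C)C)O | intermediate
7 | prop-2-ynoic acid | C#CC(=O)O | starting material
8 | (4E,7S)-10-methyl-6-methylidene-3-oxoundeca-4,9-dien-7-yl prop-2-ynoate | CCC(=O)/C=C/C(=C)[C@H](CC=C(C)C)OC(=O)C#C | intermediate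
9 | (2Z,4E,7S)-3-[(tert-butyldimethylsilyl)oxy]-10-methyl-6-methylideneundeca-2,4,9-trien-7-yl prop-2-ynoate | C/C=C(O[Si](C)(C)C(C)(C)C)/C=C/C(=C)[C@H](CC=C(C)C)OC(=O)C#C | intermediate (not isolated)
10 | (3S,4aR,7S)-6-[(tert-butyldimethylsilyl)oxy]-7-methyl-4-methylidene-3-(3-methylbut-2-en-1-yl)-3,4,4a,7-tetrahydro-1H-isochromen-1-one | C[C@H]1C=C2C(=O)O[C@@H](CC=C(C)C)C(=C)[C@H]2C=C1O[Si](C)(C)C(C)(C)C | intermediate
11 | 5,6-epoxide of 10 (oxirane oxygen on the ring face opposite C4; silyloxy group on the oxirane carbon C6) | C[C@H]1C=C2C(=O)O[C@@H](CC=C(C)C)C(=C)[C@H]2[C@@H]3O[C@]13O[Si](C)(C)C(C)(C)C | intermediate (not isolated)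
12 | (3S,4aR,5S,7S)-5-[(tert-butyldimethylsilyl)oxy]-7-methyl-4-methylidene-3-(3-methylbut-2-en-1-yl)-4,4a,5,7-tetrahydro-1H-isochromene-1,6(3H)-dione | C[C@H]1C=C2C(=O)O[C@@H](CC=C(C)C)C(=C)[C@H]2[C@H](O[Si](C)(C)C(C)(C)C)C1=O | intermediate
13 | (5S,6S)-5-[(tert-butyldimethylsilyl)oxy]-6-[(3S)-3-hydroxy-6-methylhepta-1,5-dien-2-yl]-3-methyl-4-oxocyclohex-2-ene-1-carboxylic acid (both C1 epimers) | CC1=CC(C(=O)O)[C@@H](C(=C)[C@H](CC=C(C)C)O)[C@H](O[Si](C)(C)C(C)(C)C)C1=O | intermediate (not isolated)
14 | (5S,6S)-6-[(tert-butyldimethylsilyl)oxy]-5-[(3S)-3-hydroxy-6-methylhepta-1,5-dien-2-yl]-2-methylcyclohex-2-en-1-one | CC1=CC[C@@H](C(=C)[C@H](CC=C(C)C)O)[C@H](O[Si](C)(C)C(C)(C)C)C1=O | intermediate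
15 | (3S)-2-[(1S,2S)-2-[(tert-butyldimethylsilyl)oxy]-4-methyl-3-oxocyclohex-4-en-1-yl]-6-methylhepta-1,5-dien-3-yl acetate | CC1=CC[C@@H](C(=C)[C@H](CC=C(C)C)OC(C)=O)[C@H](O[Si](C)(C)C(C)(C)C)C1=O | intermediate
16 | (3S)-2-[(1S,2S)-2-hydroxy-4-methyl-3-oxocyclohex-4-en-1-yl]-6-methylhepta-1,5-dien-3-yl acetate | CC1=CC[C@@H](C(=C)[C@H](CC=C(C)C)OC(C)=O)[C@H](O)C1=O | intermediate
17 | (2Z)-2-methylbut-2-enoic acid (angelic acid) | C/C=C(/C)C(=O)O | starting material
18 | (1S,6S)-6-[(3S)-3-(acetyloxy)-6-methylhepta-1,5-dien-2-yl]-3-methyl-2-oxocyclohex-3-en-1-yl (2Z)-2-methylbut-2-enoate | CC1=CC[C@@H](C(=C)[C@H](CC=C(C)C)OC(C)=O)[C@H](OC(=O)/C(C)=C\C)C1=O | intermediate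
19 | (1S,2S,6S)-6-[(3S)-3-(acetyloxy)-6-methylhepta-1,5-dien-2-yl]-2-hydroxy-3-methylcyclohex-3-en-1-yl (2Z)-2-methylbut-2-enoate | CC1=CC[C@@H](C(=C)[C@H](CC=C(C)C)OC(C)=O)[C@H](OC(=O)/C(C)=C\C)[C@H]1O | intermediate
20 | (1R,2R,3S,4S,6S)-4-[(3S)-3-(acetyloxy)-6-methylhepta-1,5-dien-2-yl]-2-hydroxy-1-methyl-7-oxabicyclo[4.1.0]heptan-3-yl (2Z)-2-methylbut-2-enoate | C=C([C@H](CC=C(C)C)OC(C)=O)[C@@H]1C[C@@H]2O[C@]2(C)[C@H](O)[C@H]1OC(=O)/C(C)=C\C | intermediate
21 | (1S,3S,4S,6S)-4-[(3S)-3-(acetyloxy)-6-methylhepta-1,5-dien-2-yl]-1-methyl-2-oxo-7-oxabicyclo[4.1.0]heptan-3-yl (2Z)-2-methylbut-2-enoate | C=C([C@H](CC=C(C)C)OC(C)=O)[C@@H]1C[C@@H]2O[C@]2(C)C(=O)[C@H]1OC(=O)/C(C)=C\C | target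

**Step count and risks**

Total step count: 13. Longest linear sequence: 13 steps (from 1).

Steps most likely to fail:

Step 5. The cyclisation may be sluggish (the ester must adopt its less favoured conformation), and the facial preference that sets C5 rests on one stereocentre across an sp2 carbon, so facial selectivity may be poor. The fallback gives up the tether and sets out from 6. Acetylation (Ac2O, pyridine) should give the acetate F1. Soft enolisation (TBSOTf, Et3N) should give the silyl dienol ether F2. An intermolecular Diels–Alder reaction with methyl propiolate (PhMe, 90 °C) has the same polarity-controlled regiochemistry and should give the cyclohexadiene ester F3. Its two C5 epimers are diastereomers, because C8 is fixed, and would be separated by chromatography. Rubottom oxidation (DMDO; PPTS) should give the silyloxy keto ester F4. LiOH, then pH 5 at 60 °C, cleaves the methyl ester and the acetate and expels CO2 through 13, so the fallback comes back to the route at 14.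

Step 7. Relactonisation of the hydroxy acid may compete with loss of CO2, or the silyl group next to the ketone may migrate or be lost in base. The fallback removes the tether before C6 is oxygenated and sets out from 10. Hot aqueous KOH (MeOH/H2O, 65 °C; classical conditions for this ester type) should cleave the enol ether, open the lactone and decarboxylate to the hydroxy enone F5. Acetylation should give the acetate F6. Soft enolisation at C6 (TBSOTf, Et3N) should give the cross-conjugated silyl dienol ether F7. Rubottom oxidation (DMDO; PPTS), anti to the C5 substituent, comes back to the route at 15.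

Step 10. The angeloyl unit may isomerise from Z to E during activation, or acylation of the hindered C6 hydroxyl may be slow. The fallback builds the ester from the alkenyl side and not from the acid: palladium-catalysed alkoxycarbonylation of (Z)-2-bromobut-2-ene with alcohol 16 as the nucleophile (CO at 1 atm, Pd(OAc)2, Xantphos, Et3N, PhMe, 70 °C). The alkene geometry is fixed in the halide and retained through oxidative addition and CO insertion. It sets out from 16 and comes back at 18 with no new isolated compound.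

Further compounds

F1 | step 5 | (4E,7S)-10-methyl-6-methylidene-3-oxoundeca-4,9-dien-7-yl acetate | CCC(=O)/C=C/C(=C)[C@H](CC=C(C)C)OC(C)=O
F2 | step 5 | (2Z,4E,7S)-3-[(tert-butyldimethylsilyl)oxy]-10-methyl-6-methylideneundeca-2,4,9-trien-7-yl acetate | C/C=C(O[Si](C)(C)C(C)(C)C)/C=C/C(=C)[C@H](CC=C(C)C)OC(C)=O
F3 | step 5 | methyl (3S,6R)-6-[(3S)-3-(acetyloxy)-6-methylhepta-1,5-dien-2-yl]-4-[(tert-butyldimethylsilyl)oxy]-3-methylcyclohexa-1,4-diene-1-carboxylate | C[C@H]1C=C(C(=O)OC)[C@@H](C(=C)[C@H](CC=C(C)C)OC(C)=O)C=C1O[Si](C)(C)C(C)(C)C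
F4 | step 5 | methyl (3S,5S,6R)-6-[(3S)-3-(acetyloxy)-6-methylhepta-1,5-dien-2-yl]-5-[(tert-butyldimethylsilyl)oxy]-3-methyl-4-oxocyclohex-1-ene-1-carboxylate | C[C@H]1C=C(C(=O)OC)[C@@H](C(=C)[C@H](CC=C(C)C)OC(C)=O)[C@H](O[Si](C)(C)C(C)(C)C)C1=O
F5 | step 7 | (5R)-5-[(3S)-3-hydroxy-6-methylhepta-1,5-dien-2-yl]-2-methylcyclohex-2-en-1-one | CC1=CC[C@@H](C(=C)[C@H](CC=C(C)C)O)CC1=O
F6 | step 7 | (3S)-6-methyl-2-[(1R)-4-methyl-3-oxocyclohex-4-en-1-yl]hepta-1,5-dien-3-yl acetate | CC1=CC[C@@H](C(=C)[C@H](CC=C(C)C)OC(C)=O)CC1=O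
F7 | step 7 | (3S)-2-[(1R)-3-[(tert-butyldimethylsilyl)oxy]-4-methylcyclohexa-2,4-dien-1-yl]-6-methylhepta-1,5-dien-3-yl acetate | CC1=CC[C@@H](C(=C)[C@H](CC=C(C)C)OC(C)=O)C=C1O[Si](C)(C)C(C)(C)C
F0 | step 10 | none | none
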